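# Synthesis proposal for CNP0521079.1 (compound 35)

## Analysis of the target

Compound 35 is a 6,7-seco-ent-kauranoid of the 7,20-lactone class. Ring A is a 4,4-dimethylcyclohex-2-en-1-one; its C10 also belongs to a δ-lactone (C10–C20–O–C7(=O)–C8–C9) that takes the place of ring B, and this lactone is fused along C8–C9 to the bicyclo[3.2.1]octane of rings C and D. There are six stereocentres (5R,8S,9S,10S,13S,15R). C5 and C10 are vicinal on ring A, with the formyl carbon C6 and the lactone carbon C20 cis. C9 and C8 are vicinal on the lactone, with C11 and C14 cis. C13 is a bridgehead carbinol fixed by the bicycle once C8 is set, and C15 carries its hydroxyl on the endo face, toward the C9–C11–C12 bridge. C4, C10 and C8 are quaternary, so C4–C5–C10–C9–C8 is an unbroken run of congested carbons.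

The sensitive groups are:
- the aldehyde on the epimerisable C5;
- the lactone, whose C20 oxygen is β to the C1 ketone, so that ring opening invites retro-aldol loss of C20;
- the 15-hydroxy-16-ene allylic alcohol, which can isomerise in acid;
- the ring A enone.

The difficulty lies in building the two quaternary centres C10 and C8 with the right neighbours, and in keeping four carbonyl-level carbons (C1, C6, C7, C15) and two alcohols apart. The strategy rests on one feature: C20 on C10 and C6 on C5 are vicinal, cis and both oxygenated, and C10=C5 is the enone double bond of ring A as long as C1 is a ketone. A cyclobutane C10–C20–C6–C5 fused to ring A therefore contains both bonds, and its C6–C20 bond can be excised afterwards.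

## Retrosynthetic reasoning

**35 back to 33.** No skeletal bond is cut. In 34 the aldehyde is held as a cyclic acetal and the C13 hydroxyl as a silyl ether. The C15 carbinol is traced to the ketone of 33, because hydride delivery from the open exo face of the two-carbon bridge gives the endo alcohol. The forward reduction has to prefer C15 to the ring A carbonyl.

**33 back to 28.** The exocyclic C16=C17 bond is removed to give 30, whose C16 methylene is the only enolisable position. The C13–C16 bond is then cut as an aldol, since the C13 hydroxyl and the C15 oxygen are 1,3-related. This opens ring D and leads to the 1,4-diketone 28. The bridged closure can occur in one sense only, so C13 needs no separate control.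

**28 back to 23.** The C8–C14 bond joins two carbonyl α-carbons, so it is cut as an oxidative coupling of two enolates in 26. This makes the quaternary C8 from a planar carbon under the direction of C9. The acetyl group on C8 of 25 (C15 and C16) is cut as a Claisen-type acylation of lactone 23. The C13 ketone stays masked until the acylation is done.

**23 back to 20.** The C2=C3 double bond is placed early. The ring A enone has no acidic hydrogen, which leaves the lactone of 23 as the only enolisable site. Acetal 21 protects the aldehyde of 20 against the bases that follow.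

**20 back to 18.** Reconnecting C6 to C20 turns the keto aldehyde into cyclobutanol 19. In the forward direction an alkoxy radical at O6 breaks C6–C20 and the C20 radical is capped by hydrogen. The oxygen on C6 is carried as a silyl ether in 18 and not as an ester: it can then be freed under buffered fluoride without generating an alkoxide next to the lactone.

**18 back to 17 (key disconnection).** C10–C20 and C5–C6 are cut together. The precursor is the ring A enone 17, with a 2-silyloxyvinyl ester tethered to C10 through C9–C8–C7. One photochemical step has to form two C–C bonds, the lactone and the cyclobutane, and set C10 and C5.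

**17 back to 12.** The enol ether comes from aldehyde 16 by soft enolisation, and 16 from the allyl ester 14 by oxidative cleavage. The enone of 14 is released from ketal 13, and the allyl ester is exchanged for the ethyl ester of 12.

**12 back to 1, 6 and 9.** The C9–C10 bond is cut as an asymmetric conjugate addition of the alkenyl boronate 5 to enoate 11. This sets C9, the centre that later steers the photocycloaddition. Boronate 5 comes from enone 1 through 2 and 3. Enoate 11 comes from keto ester 6 through 7 and 8 and from phosphonate 9.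

## Alternatives that were turned down

**Alternative 1:** This plan cuts the C9–C10 bond and the lactone C–O bond. A complete ring C/D acid would be esterified to the C20 hydroxyl of a ring A formyl dienone. A carbon radical released at C9 under stannane chain conditions would then add to C10, closing the lactone and giving A1, the 15-O-silyl ether of 35.
- For it: it is highly convergent, the radical and the doubly activated alkene are polarity-matched, and A1 is one deprotection from the target.
- Against it: the radical must attack a fully substituted alkene carbon to make a quaternary centre. It must do so through an ester tether whose reactive rotamer is sparsely populated, while premature reduction of the radical competes. C9, C10 and C5 would all be set in that one step with only the remote C8 to direct them. The enantiopure bicyclooctane acid with C8, C13 and C15 in place is itself a long synthesis.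
- Comparison: A1 is clearly stronger on convergence and on late-stage brevity. The chosen route offers instead achiral bulk starting materials, a cis C5/C10 relation enforced by a four-membered ring, and a key step placed early, where failure costs little.

**Alternative 2:** This plan cuts C8–C9. An Ireland–Claisen ring contraction of the silyl ketene acetal of an alkenyl δ-lactone would form C8–C9, break the O–C12 bond and close ring C, giving the cyclohexene acid A2.
- For it: the rearrangement is concerted, the ketene acetal geometry is fixed by the ring, and chirality is relayed from a carbinol centre to the vicinal C8/C9 pair. The alkyne on C8 is a good handle for ring D.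
- Against it: C10 and C5 must already be in place, so the ring A problem is moved elsewhere. The new bond joins a carbon attached to quaternary C10 to the quaternary C8, which is a very crowded sigmatropic transition state. After A2, the lactone, ring D, the ring A enone and the C15 oxygen are all still missing. An allylic oxidation of the 16-ene would be expected to bring oxygen to the open exo face, whereas 35 has the endo hydroxyl, so an oxidation–reduction detour would follow.
- Comparison: on control of C8 and C9 this alternative is stronger than the oxidative coupling used here. The chosen route answers with a single step that makes the lactone, C10 and C5 together, and with a C15 centre set directly by reduction.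

**Alternative 3:** This plan cuts C13–C14. A Dowd–Beckwith ring expansion would insert a bromomethyl carbon on C8 into a cyclopentanone, giving the lactone-fused cyclohexanone A3.
- For it: this is a dependable chain reaction on an easily made β-keto lactone, and it delivers the C13 ketone that a ring D aldol needs.
- Against it: the step adds one carbon and one bond. It leaves C8 tertiary next to an enolisable C13 ketone, which makes the later quaternisation of C8 awkward. It presupposes ring A, the lactone, C5 and C10, which are the hard part of the molecule.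
- Comparison: it is more reliable than a photocycloaddition, and that is conceded. The chosen key step builds far more of the target at once (two bonds, two rings, C10 and C5).

Key step: step 12

Remark on the chemistry: atoms are labelled C1–C20 in ent-kaurane numbering throughout; enol ether 17 is taken as the Z isomer expected from soft enolisation, and the E isomer should serve equally, because C6 becomes trigonal again in step 14.

## Route

Step 1
Reactants: 1 4,4-dimethylcyclohex-2-en-1-one
Product: 2 2-iodo-4,4-dimethylcyclohex-2-en-1-one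
Conditions: I2, pyridine, CH2Cl2, 0 °C → rt
Reagents that add atoms: iodine, II
Why: α-Iodination of an enone by conjugate addition of pyridine, iodination of the enolate and elimination; C4 is quaternary, so only C2 can be substituted.

Step 2
Reactants: 2 2-iodo-4,4-dimethylcyclohex-2-en-1-one
Product: 3 6-iodo-8,8-dimethyl-1,4-dioxaspiro[4.5]dec-6-ene
Conditions: HOCH2CH2OH, p-TsOH·H2O (cat.), benzene, reflux (Dean–Stark)
Reagents that add atoms: ethane-1,2-diol, OCCO
Why: Acid-catalysed ketalisation with azeotropic removal of water; the quaternary C4 stops the double bond from moving, so the alkenyl iodide is kept.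

Step 3
Reactants: 3 6-iodo-8,8-dimethyl-1,4-dioxaspiro[4.5]dec-6-ene
Product: 5 2-(8,8-dimethyl-1,4-dioxaspiro[4.5]dec-6-en-6-yl)-4,4,5,5-tetramethyl-1,3,2-dioxaborolane, via alkenyllithium 4 (not isolated)
Conditions: n-BuLi, THF, −78 °C; then i-PrOBpin, −78 °C → rt; aq. NH4Cl
Reagents that add atoms: n-butyllithium, [Li]CCCC (lithium of intermediate 4 only); 2-isopropoxy-4,4,5,5-tetramethyl-1,3,2-dioxaborolane, CC(C)OB1OC(C)(C)C(C)(C)O1
Why: Iodine–lithium exchange gives the alkenyllithium, which is trapped at boron; loss of isopropoxide from the ate complex leaves the pinacol boronate.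

Step 4
Reactants: 6 ethyl levulinate (ethyl 4-oxopentanoate)
Product: 7 ethyl 3-(2-methyl-1,3-dioxolan-2-yl)propanoate
Conditions: HOCH2CH2OH, p-TsOH·H2O (cat.), toluene, reflux (Dean–Stark)
Reagents that add atoms: ethane-1,2-diol, OCCO
Why: Standard ketalisation of the ketone; the ester is untouched and the ketal masks C13 through the organometallic and photochemical steps.

Step 5
Reactants: 7 ethyl 3-(2-methyl-1,3-dioxolan-2-yl)propanoate
Product: 8 3-(2-methyl-1,3-dioxolan-2-yl)propanal
Conditions: DIBAL-H, CH2Cl2, −78 °C; Rochelle salt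
Reagents that add atoms: none
Why: At −78 °C the aluminium hemiacetal is stable and releases the aldehyde only on work-up (partial reduction of an ester).

Step 6
Reactants: 8 3-(2-methyl-1,3-dioxolan-2-yl)propanal; 9 triethyl phosphonoacetate
Product: 11 ethyl (2E)-5-(2-methyl-1,3-dioxolan-2-yl)pent-2-enoate, via sodium phosphonate carbanion 10 (not isolated)
Conditions: NaH, THF, 0 °C; then 8, 0 °C → rt
Reagents that add atoms: sodium hydride, [Na+].[H-] (sodium of intermediate 10 only)
Why: Horner–Wadsworth–Emmons olefination of a stabilised phosphonate carbanion, which gives the (E)-enoate.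

Step 7
Reactants: 5 2-(8,8-dimethyl-1,4-dioxaspiro[4.5]dec-6-en-6-yl)-4,4,5,5-tetramethyl-1,3,2-dioxaborolane; 11 ethyl (2E)-5-(2-methyl-1,3-dioxolan-2-yl)pent-2-enoate
Product: 12 ethyl (3R)-3-(8,8-dimethyl-1,4-dioxaspiro[4.5]dec-6-en-6-yl)-5-(2-methyl-1,3-dioxolan-2-yl)pentanoate
Conditions: [RhCl(C2H4)2]2 (2.5 mol %), 2,5-diphenylbicyclo[2.2.2]octa-2,5-diene (5.5 mol %; the enantiomer that furnishes the (3R) product), KOH (aq., 0.5 equiv), dioxane/H2O (10:1), 50 °C
Reagents that add atoms: none
Why: Rhodium-catalysed asymmetric 1,4-addition of an alkenylboron reagent to an enoate (Hayashi–Miyaura reaction): transmetalation gives an alkenylrhodium species that inserts the enoate on the face left open by the C2-symmetric diene, and water protonates the rhodium enolate. The ligand alone sets C9 (3R); a cyclic allene would be needed for β-alkoxide loss from the alkenylrhodium, so the neighbouring ketal is safe.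

Step 8
Reactants: 12 ethyl (3R)-3-(8,8-dimethyl-1,4-dioxaspiro[4.5]dec-6-en-6-yl)-5-(2-methyl-1,3-dioxolan-2-yl)pentanoate
Product: 13 prop-2-en-1-yl (3R)-3-(8,8-dimethyl-1,4-dioxaspiro[4.5]dec-6-en-6-yl)-5-(2-methyl-1,3-dioxolan-2-yl)pentanoate
Conditions: Ti(Oi-Pr)4 (0.2 equiv), allyl alcohol, 85 °C
Reagents that add atoms: prop-2-en-1-ol, C=CCO
Why: Titanate-mediated transesterification under neutral conditions that spare both ketals; the excess of allyl alcohol drives the exchange.

Step 9
Reactants: 13 prop-2-en-1-yl (3R)-3-(8,8-dimethyl-1,4-dioxaspiro[4.5]dec-6-en-6-yl)-5-(2-methyl-1,3-dioxolan-2-yl)pentanoate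
Product: 14 prop-2-en-1-yl (3R)-3-(3,3-dimethyl-6-oxocyclohex-1-en-1-yl)-5-(2-methyl-1,3-dioxolan-2-yl)pentanoate
Conditions: oxalic acid (5% aq.), THF, 0 °C → rt
Reagents that add atoms: water, O
Why: Selective hydrolysis of an α,β-unsaturated ketal: the ring ketal ionises to an allyl-stabilised oxocarbenium ion and ends as a conjugated enone, so it should go well before the isolated C13 ketal.

Step 10
Reactants: 14 prop-2-en-1-yl (3R)-3-(3,3-dimethyl-6-oxocyclohex-1-en-1-yl)-5-(2-methyl-1,3-dioxolan-2-yl)pentanoate
Product: 16 2-oxoethyl (3R)-3-(3,3-dimethyl-6-oxocyclohex-1-en-1-yl)-5-(2-methyl-1,3-dioxolan-2-yl)pentanoate, via vicinal diol 15 (not isolated)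
Conditions: OsO4 (2 mol %), NaIO4, 2,6-lutidine, dioxane/H2O (3:1), rt
Reagents that add atoms: osmium tetroxide, O=[Os](=O)(=O)=O (oxygen atoms of 15 and the aldehyde oxygen of 16); sodium periodate, [Na+].[O-]I(=O)(=O)=O (terminal oxidant that restores OsO4)
Why: Lemieux–Johnson cleavage: OsO4 takes the monosubstituted allyl alkene in preference to the electron-poor, trisubstituted and crowded enone alkene, and periodate cleaves the diol.

Step 11
Reactants: 16 2-oxoethyl (3R)-3-(3,3-dimethyl-6-oxocyclohex-1-en-1-yl)-5-(2-methyl-1,3-dioxolan-2-yl)pentanoate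
Product: 17 (Z)-2-[(tert-butyldimethylsilyl)oxy]ethenyl (3R)-3-(3,3-dimethyl-6-oxocyclohex-1-en-1-yl)-5-(2-methyl-1,3-dioxolan-2-yl)pentanoate
Conditions: TBSOTf (1.1 equiv), Et3N, CH2Cl2, −78 °C
Reagents that add atoms: tert-butyldimethylsilyl trifluoromethanesulfonate, CC(C)(C)[Si](C)(C)OS(=O)(=O)C(F)(F)F
Why: Soft enolisation: the unhindered aldehyde, whose α-hydrogens are acidified by the acyloxy group, is silylated on oxygen and deprotonated by the amine. With one equivalent of triflate at −78 °C the hindered ring A ketone should stay untouched.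

Step 12
Reactants: 17 (Z)-2-[(tert-butyldimethylsilyl)oxy]ethenyl (3R)-3-(3,3-dimethyl-6-oxocyclohex-1-en-1-yl)-5-(2-methyl-1,3-dioxolan-2-yl)pentanoate
Product: 18 cyclobutane photoadduct, C6 silyl ether
Conditions: hν (350 nm, Pyrex), MeCN (0.005 M, degassed), rt
Reagents that add atoms: none
Why: Excitation of the enone and intersystem crossing give the twisted triplet, which attacks the electron-rich enol ether; C10 bonds to C20 first, leaving a 1,4-biradical (C5 alkyl, C6 α-silyloxy) that closes the four-membered ring after spin inversion. The closest known reaction type is the intramolecular enone–alkene [2+2] photocycloaddition with enol ether or enol ester partners, giving the straight adduct. The δ-lactone closes in the first bond-forming event as a 6-exo ring through the ester tether, in a chair-like arrangement with C11 equatorial; the cyclobutane closes by recombination of the 1,4-biradical. C10 is controlled by C9: in the conformer that minimises allylic strain H-9 lies in the enone plane next to H-5, so the tether carbon C8 and C11 sit on opposite faces and C20 arrives from the face of C8. C5 follows from the cis fusion of the four-membered ring to ring A, C20 from its cis fusion to the lactone, and C6, which may scramble in the biradical, is trigonal again after step 14. The step needs straight and not crossed regiochemistry, which is secured because bonding of C10 to C6 would require a seven-membered ring, and it needs the correct enone face, which C9 provides. High dilution suppresses dimerisation, and irradiation at 350 nm keeps the saturated product ketone from absorbing.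

Step 13
Reactants: 18 cyclobutane photoadduct, C6 silyl ether
Product: 19 cyclobutanol lactone (C6 hydroxyl free)
Conditions: HF·pyridine, pyridine, THF, 0 °C
Reagents that add atoms: none
Why: Fluoride-mediated desilylation under buffered, non-basic conditions; no alkoxide is formed, so the lactone acyl group does not migrate and the C20 oxygen stays acylated (no retro-aldol opening).

Step 14
Reactants: 19 cyclobutanol lactone (C6 hydroxyl free)
Product: 20 10,10-dimethyl-5-[2-(2-methyl-1,3-dioxolan-2-yl)ethyl]-3,7-dioxo-2-oxaspiro[5.5]undecane-11-carbaldehyde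
Conditions: [Ir(dF(CF3)ppy)2(5,5′-d(CF3)bpy)]PF6 (2 mol %), 2,4,6-triisopropylbenzenethiol (25 mol %), 2,4,6-collidine, PhCF3, blue LEDs, rt
Reagents that add atoms: none
Why: Redox-neutral ring-opening isomerisation of a cycloalkanol: proton-coupled electron transfer to the excited iridium complex and the base turns O–H into an alkoxy radical, and strain-driven β-scission breaks C6–C20. This bond is preferred to C5–C6 because its cleavage leaves the oxygen-stabilised C20 radical, which then takes a hydrogen atom from the thiol. C6 becomes the aldehyde and C20 the lactone methylene; C5 and C10 are not touched.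

Step 15
Reactants: 20 10,10-dimethyl-5-[2-(2-methyl-1,3-dioxolan-2-yl)ethyl]-3,7-dioxo-2-oxaspiro[5.5]undecane-11-carbaldehyde
Product: 21 11-(1,3-dioxolan-2-yl)-10,10-dimethyl-5-[2-(2-methyl-1,3-dioxolan-2-yl)ethyl]-2-oxaspiro[5.5]undecane-3,7-dione
Conditions: TMSOCH2CH2OTMS, TMSOTf (cat.), CH2Cl2, −78 → −20 °C
Reagents that add atoms: 1,2-bis(trimethylsilyloxy)ethane, C[Si](C)(C)OCCO[Si](C)(C)C
Why: Noyori acetalisation, which at low temperature takes the aldehyde and leaves the neopentyl C1 ketone; no base is present, so C5 keeps its configuration.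

Step 16
Reactants: 21 11-(1,3-dioxolan-2-yl)-10,10-dimethyl-5-[2-(2-methyl-1,3-dioxolan-2-yl)ethyl]-2-oxaspiro[5.5]undecane-3,7-dione
Product: 23 11-(1,3-dioxolan-2-yl)-10,10-dimethyl-5-[2-(2-methyl-1,3-dioxolan-2-yl)ethyl]-2-oxaspiro[5.5]undec-8-ene-3,7-dione, via trimethylsilyl enol ether 22 (not isolated)
Conditions: LiHMDS, TMSCl, THF, −78 °C; then Pd(OAc)2, MeCN, rt
Reagents that add atoms: chlorotrimethylsilane, C[Si](C)(C)Cl (silyl group of intermediate 22 only)
Why: Saegusa–Ito oxidation: the ketone, more acidic than the lactone, enolises toward C2 only (C10 is quaternary), and the oxa-π-allylpalladium species loses the C3 hydride. The new enone has no enolisable hydrogen, which leaves the lactone as the only acidic site for step 17.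

Step 17
Reactants: 23 11-(1,3-dioxolan-2-yl)-10,10-dimethyl-5-[2-(2-methyl-1,3-dioxolan-2-yl)ethyl]-2-oxaspiro[5.5]undec-8-ene-3,7-dione
Product: 25 4-acetyl-11-(1,3-dioxolan-2-yl)-10,10-dimethyl-5-[2-(2-methyl-1,3-dioxolan-2-yl)ethyl]-2-oxaspiro[5.5]undec-8-ene-3,7-dione, via lithium lactone enolate 24 (not isolated)
Conditions: LiHMDS (2.2 equiv), THF, −78 °C; then AcN(OMe)Me, −78 → −20 °C; aq. NH4Cl
Reagents that add atoms: N-methoxy-N-methylacetamide, CC(=O)N(C)OC; lithium hexamethyldisilazide, [Li]N([Si](C)(C)C)[Si](C)(C)C (lithium of intermediate 24 only)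
Why: Claisen-type C-acylation of a lactone enolate with a Weinreb amide; the chelated tetrahedral adduct keeps the acyl group from reacting twice and from going to oxygen. C8 is enolisable in 25, so its configuration at this stage does not matter.

Step 18
Reactants: 25 4-acetyl-11-(1,3-dioxolan-2-yl)-10,10-dimethyl-5-[2-(2-methyl-1,3-dioxolan-2-yl)ethyl]-2-oxaspiro[5.5]undec-8-ene-3,7-dione
Product: 26 4-acetyl-11-(1,3-dioxolan-2-yl)-10,10-dimethyl-5-(3-oxobutyl)-2-oxaspiro[5.5]undec-8-ene-3,7-dione
Conditions: PPTS (cat.), acetone/H2O (20:1), 35 °C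
Reagents that add atoms: water, O
Why: A ketone-derived dioxolane hydrolyses orders of magnitude faster than the aldehyde-derived, neopentyl dioxolane at C6, so mild acid should free only the C13 ketone.

Step 19
Reactants: 26 4-acetyl-11-(1,3-dioxolan-2-yl)-10,10-dimethyl-5-(3-oxobutyl)-2-oxaspiro[5.5]undec-8-ene-3,7-dione
Product: 28 tricyclic acetyl diketo lactone (ring C closed), via dilithium bis-enolate 27 (not isolated)
Conditions: LDA (2.3 equiv), THF, −78 °C; then [Fe(DMF)3Cl2][FeCl4], DMF, −78 → 0 °C
Reagents that add atoms: lithium diisopropylamide, [Li]N(C(C)C)C(C)C (lithium of intermediate 27 only)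
Why: Intramolecular oxidative coupling of a 1,3-dicarbonyl enolate with a ketone enolate: the β-keto lactone is deprotonated first, then the methyl ketone at its methyl group under kinetic control, and one-electron oxidation by trivalent iron joins C8 to C14 in a six-membered ring. The new bond forms axially on the lactone ring, on the side of the C9–C11 bond, which gives the cis ring fusion and therefore the C8 configuration of 35.

Step 20
Reactants: 28 tricyclic acetyl diketo lactone (ring C closed)
Product: 30 tetracyclic 15-ketone, C13 trimethylsilyl ether (ring D closed), via lithium aldolate 29 (not isolated)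
Conditions: LiHMDS (1.05 equiv), THF, −78 → −30 °C; then TMSCl, −78 °C
Reagents that add atoms: chlorotrimethylsilane, C[Si](C)(C)Cl; lithium hexamethyldisilazide, [Li]N([Si](C)(C)C)[Si](C)(C)C (lithium of intermediate 29 only)
Why: Intramolecular aldol addition of a 1,4-diketone: the C16 enolate of the acetyl group adds to the C13 ketone across ring C, which is possible only from the axial acetyl conformer and therefore fixes C13. Dehydration would need a bridgehead alkene and does not occur, enolates at other positions can equilibrate into this productive one, and silylation of the aldolate closes the retro-aldol path.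

Step 21
Reactants: 30 tetracyclic 15-ketone, C13 trimethylsilyl ether (ring D closed)
Product: 33 16-methylene 15-ketone (bis-enone), via Mannich base 31 (not isolated), via quaternary ammonium iodide 32 (not isolated)
Conditions: LiHMDS, THF, −78 °C; CH2=NMe2+ I−; then MeI, CH2Cl2, rt; then DBU
Reagents that add atoms: N,N-dimethylmethyleneiminium iodide (Eschenmoser's salt), C=[N+](C)C.[I-]; iodomethane, CI (methyl group of intermediate 32 only)
Why: α-Methylenation by aminomethylation and elimination: C16 is the only enolisable carbon left, its enolate is trapped by the iminium salt, and quaternisation followed by base expels trimethylamine to give the exocyclic enone.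

Step 22
Reactants: 33 16-methylene 15-ketone (bis-enone)
Product: 34 15-hydroxy-16-ene, C13 trimethylsilyl ether, C6 dioxolane
Conditions: NaBH4 (1 equiv), CeCl3·7H2O, MeOH, −78 °C
Reagents that add atoms: none
Why: Luche 1,2-reduction: the C15 carbonyl sits in the strained bicycle next to a tied-back bridgehead and should react before the ring A carbonyl, which is screened by the freely projecting substituents of C10. Hydride enters from the exo face, away from the C9–C11–C12 bridge, and so places the hydroxyl endo (15R).

Step 23
Reactants: 34 15-hydroxy-16-ene, C13 trimethylsilyl ether, C6 dioxolane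
Product: 35 CNP0521079.1, 13,15-dihydroxy-1,6-dioxo-6,7-seco-ent-kaura-2,16-dien-7,20-olide
Conditions: PPTS, acetone/H2O (5:1), 45 °C
Reagents that add atoms: water, O
Why: Mild acid hydrolysis of the dioxolane and of the tertiary silyl ether; the weak acid is chosen to spare the allylic alcohol, the bridgehead alcohol cannot ionise, and C5 is not expected to epimerise under these conditions.

## Compound list

1 | 4,4-dimethylcyclohex-2-en-1-one | CC1(C)CCC(=O)C=C1 | starting material
2 | 2-iodo-4,4-dimethylcyclohex-2-en-1-one | CC1(C)CCC(=O)C(I)=C1 | intermediate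
3 | 6-iodo-8,8-dimethyl-1,4-dioxaspiro[4.5]dec-6-ene | CC1(C)CCC2(OCCO2)C(I)=C1 | intermediate
4 | (8,8-dimethyl-1,4-dioxaspiro[4.5]dec-6-en-6-yl)lithium, formed in situ | [Li]C1=CC(C)(C)CCC12OCCO2 | intermediate
5 | 2-(8,8-dimethyl-1,4-dioxaspiro[4.5]dec-6-en-6-yl)-4,4,5,5-tetramethyl-1,3,2-dioxaborolane | CC1(C)CCC2(OCCO2)C(=C1)B3OC(C)(C)C(C)(C)O3 | intermediate
6 | ethyl levulinate (ethyl 4-oxopentanoate) | CCOC(=O)CCC(C)=O | starting material
7 | ethyl 3-(2-methyl-1,3-dioxolan-2-yl)propanoate | CCOC(=O)CCC1(C)OCCO1 | intermediate
8 | 3-(2-methyl-1,3-dioxolan-2-yl)propanal | O=CCCC1(C)OCCO1 | intermediate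
9 | triethyl phosphonoacetate | CCOC(=O)CP(=O)(OCC)OCC | starting material
10 | sodium salt of the carbanion of 9, formed in situ | [Na+].CCOC(=O)[CH-]P(=O)(OCC)OCC | intermediate
11 | ethyl (2E)-5-(2-methyl-1,3-dioxolan-2-yl)pent-2-enoate | CCOC(=O)/C=C/CCC1(C)OCCO1 | intermediate
12 | ethyl (3R)-3-(8,8-dimethyl-1,4-dioxaspiro[4.5]dec-6-en-6-yl)-5-(2-methyl-1,3-dioxolan-2-yl)pentanoate | CC1(OCCO1)CC[C@H](CC(=O)OCC)C2=CC(C)(C)CCC23OCCO3 | intermediate
13 | prop-2-en-1-yl (3R)-3-(8,8-dimethyl-1,4-dioxaspiro[4.5]dec-6-en-6-yl)-5-(2-methyl-1,3-dioxolan-2-yl)pentanoate | CC1(OCCO1)CC[C@H](CC(=O)OCC=C)C2=CC(C)(C)CCC23OCCO3 | intermediate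
14 | prop-2-en-1-yl (3R)-3-(3,3-dimethyl-6-oxocyclohex-1-en-1-yl)-5-(2-methyl-1,3-dioxolan-2-yl)pentanoate | CC1(OCCO1)CC[C@H](CC(=O)OCC=C)C2=CC(C)(C)CCC2=O | intermediate
15 | 2,3-dihydroxypropyl (3R)-3-(3,3-dimethyl-6-oxocyclohex-1-en-1-yl)-5-(2-methyl-1,3-dioxolan-2-yl)pentanoate, formed in situ, both carbinol epimers | CC1(OCCO1)CC[C@H](CC(=O)OCC(O)CO)C2=CC(C)(C)CCC2=O | intermediate
16 | 2-oxoethyl (3R)-3-(3,3-dimethyl-6-oxocyclohex-1-en-1-yl)-5-(2-methyl-1,3-dioxolan-2-yl)pentanoate | CC1(OCCO1)CC[C@H](CC(=O)OCC=O)C2=CC(C)(C)CCC2=O | intermediate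
17 | (Z)-2-[(tert-butyldimethylsilyl)oxy]ethenyl (3R)-3-(3,3-dimethyl-6-oxocyclohex-1-en-1-yl)-5-(2-methyl-1,3-dioxolan-2-yl)pentanoate | CC1(OCCO1)CC[C@H](CC(=O)O/C=C\O[Si](C)(C)C(C)(C)C)C2=CC(C)(C)CCC2=O | intermediate
18 | cyclobutane photoadduct, C6 silyl ether: ring A 4,4-dimethylcyclohexan-1-one cis-fused at C5–C10 to the cyclobutane C5–C6–C20–C10; δ-lactone C7(=O)–O–C20 fused at C10–C20; tert-butyldimethylsilyloxy on C6 cis to the lactone oxygen on C20, on the cyclobutane face remote from ring A; 2-(2-methyl-1,3-dioxolan-2-yl)ethyl on C9; C5, C9 and C10 as in 35 | CC1(OCCO1)CC[C@@H]2CC(=O)O[C@H]3[C@@H](O[Si](C)(C)C(C)(C)C)[C@@H]4C(C)(C)CCC(=O)[C@]234 | intermediate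
19 | cyclobutanol lactone: as 18 with a free hydroxyl on C6 | CC1(OCCO1)CC[C@@H]2CC(=O)O[C@H]3[C@@H](O)[C@@H]4C(C)(C)CCC(=O)[C@]234 | intermediate
20 | 10,10-dimethyl-5-[2-(2-methyl-1,3-dioxolan-2-yl)ethyl]-3,7-dioxo-2-oxaspiro[5.5]undecane-11-carbaldehyde (spiro positions 11, 5 and 6 are kaurane C5, C9 and C10, configured as in 35) | CC1(OCCO1)CC[C@@H]2CC(=O)OC[C@]23C(=O)CCC(C)(C)[C@H]3C=O | intermediate
21 | 11-(1,3-dioxolan-2-yl)-10,10-dimethyl-5-[2-(2-methyl-1,3-dioxolan-2-yl)ethyl]-2-oxaspiro[5.5]undecane-3,7-dione (C5, C9, C10 as in 35) | CC1(OCCO1)CC[C@@H]2CC(=O)OC[C@]23C(=O)CCC(C)(C)[C@H]3C4OCCO4 | intermediate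
22 | 11-(1,3-dioxolan-2-yl)-10,10-dimethyl-5-[2-(2-methyl-1,3-dioxolan-2-yl)ethyl]-7-[(trimethylsilyl)oxy]-2-oxaspiro[5.5]undec-7-en-3-one, formed in situ | CC1(OCCO1)CC[C@@H]2CC(=O)OC[C@]23C(O[Si](C)(C)C)=CCC(C)(C)[C@H]3C4OCCO4 | intermediate
23 | 11-(1,3-dioxolan-2-yl)-10,10-dimethyl-5-[2-(2-methyl-1,3-dioxolan-2-yl)ethyl]-2-oxaspiro[5.5]undec-8-ene-3,7-dione (C5, C9, C10 as in 35) | CC1(OCCO1)CC[C@@H]2CC(=O)OC[C@]23C(=O)C=CC(C)(C)[C@H]3C4OCCO4 | intermediate
24 | lithium enolate of lactone 23 (C7–C8), formed in situ | [Li+].CC1(OCCO1)CC[C@@H]2C=C([O-])OC[C@]23C(=O)C=CC(C)(C)[C@H]3C4OCCO4 | intermediate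
25 | 4-acetyl-11-(1,3-dioxolan-2-yl)-10,10-dimethyl-5-[2-(2-methyl-1,3-dioxolan-2-yl)ethyl]-2-oxaspiro[5.5]undec-8-ene-3,7-dione (acetyl on kaurane C8; C8 epimers and enol form) | CC1(OCCO1)CC[C@@H]2C(C(C)=O)C(=O)OC[C@]23C(=O)C=CC(C)(C)[C@H]3C4OCCO4 | intermediate
26 | 4-acetyl-11-(1,3-dioxolan-2-yl)-10,10-dimethyl-5-(3-oxobutyl)-2-oxaspiro[5.5]undec-8-ene-3,7-dione (C8 epimers and enol form) | CC(=O)CC[C@@H]1C(C(C)=O)C(=O)OC[C@]12C(=O)C=CC(C)(C)[C@H]2C3OCCO3 | intermediate
27 | dilithium bis-enolate of 26 (C8=C15 enolate of the β-keto lactone and C13=C14 enolate of the methyl ketone), formed in situ | [Li+].[Li+].C=C([O-])CC[C@@H]1C(=C(C)[O-])C(=O)OC[C@]12C(=O)C=CC(C)(C)[C@H]2C3OCCO3 | intermediate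
28 | tricyclic acetyl diketo lactone: cyclohexanone ring C (C8, C9, C11, C12, C13 ketone, C14) cis-fused at C8–C9 to the δ-lactone, acetyl (C15, C16) on C8, ring A enone and C6 dioxolane as in 23; C5, C8, C9, C10 as in 35 | CC(=O)[C@]12CC(=O)CC[C@H]1[C@]3(COC2=O)C(=O)C=CC(C)(C)[C@H]3C4OCCO4 | intermediate
29 | lithium C13 alkoxide of the ring D aldol, formed in situ | [Li+].C1C(=O)[C@]23C[C@@]1([O-])CC[C@H]2[C@]1(COC3=O)C(=O)C=CC(C)(C)[C@H]1C4OCCO4 | intermediate
30 | tetracyclic 15-ketone: 6,6-(ethylenedioxy)-1,15-dioxo-13-[(trimethylsilyl)oxy]-17-nor-6,7-seco-ent-kaur-2-en-7,20-olide; C5, C8, C9, C10, C13 as in 35 | C1C(=O)[C@]23C[C@@]1(O[Si](C)(C)C)CC[C@H]2[C@]1(COC3=O)C(=O)C=CC(C)(C)[C@H]1C4OCCO4 | intermediate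
31 | 16-[(dimethylamino)methyl] derivative of 30 (Mannich base, C16 epimers), formed in situ | CN(C)CC1C(=O)[C@]23C[C@@]1(O[Si](C)(C)C)CC[C@H]2[C@]1(COC3=O)C(=O)C=CC(C)(C)[C@H]1C4OCCO4 | intermediate
32 | trimethylammonium iodide of 31, formed in situ | [I-].C[N+](C)(C)CC1C(=O)[C@]23C[C@@]1(O[Si](C)(C)C)CC[C@H]2[C@]1(COC3=O)C(=O)C=CC(C)(C)[C@H]1C4OCCO4 | intermediate
33 | bis-enone: 6,6-(ethylenedioxy)-1,15-dioxo-13-[(trimethylsilyl)oxy]-6,7-seco-ent-kaura-2,16-dien-7,20-olide | C=C1C(=O)[C@]23C[C@@]1(O[Si](C)(C)C)CC[C@H]2[C@]1(COC3=O)C(=O)C=CC(C)(C)[C@H]1C4OCCO4 | intermediate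
34 | (15R)-6,6-(ethylenedioxy)-15-hydroxy-1-oxo-13-[(trimethylsilyl)oxy]-6,7-seco-ent-kaura-2,16-dien-7,20-olide (hydroxyl endo, toward the C9–C11–C12 bridge) | C=C1[C@@H](O)[C@]23C[C@@]1(O[Si](C)(C)C)CC[C@H]2[C@]1(COC3=O)C(=O)C=CC(C)(C)[C@H]1C4OCCO4 | intermediate
35 | CNP0521079.1: (5R,8S,9S,10S,13S,15R)-13,15-dihydroxy-1,6-dioxo-6,7-seco-ent-kaura-2,16-dien-7,20-olide | C=C1[C@@H](O)[C@]23C[C@@]1(O)CC[C@H]2[C@]1(COC3=O)C(=O)C=CC(C)(C)[C@H]1C=O | target

## Step count and least certain steps

Total: 23 steps. Longest linear sequence: 20 steps (steps 1–3 or 4–6, then 7–23).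

**Step 12 (key step).** The ester tether prefers the rotamer in which C20 points away from C10, and the triplet lives too briefly for rotation. Closure may therefore be slow, and the usual escape routes of a 4,4-dimethylcyclohexenone triplet (skeletal rearrangement, dimerisation, hydrogen abstraction) may take over. The facial bias from C9 is also conformational and may prove modest.

Fallback: exchange the ester tether for a freely rotating ether and restore the lactone carbonyl afterwards. It sets out from 12 and comes back at 18.
- LiAlH4 reduces the ester to (3R)-3-(8,8-dimethyl-1,4-dioxaspiro[4.5]dec-6-en-6-yl)-5-(2-methyl-1,3-dioxolan-2-yl)pentan-1-ol F1.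
- NaH and allyl bromide give its allyl ether F2.
- Aqueous oxalic acid frees the ring A enone F3.
- OsO4/NaIO4 gives the (2-oxoethyl) ether F4.
- TBSOTf/Et3N gives the (Z)-2-silyloxyvinyl ether F5.
- Irradiation at 350 nm closes the tetrahydropyran-fused cyclobutane F6.
- RuCl3 (cat.)/NaIO4 oxidises the unhindered ether methylene C7 to the lactone carbonyl, which gives 18.

**Step 14.** The alkoxy radical may break C5–C6 instead of C6–C20. The C20 radical may shift onto the C1 carbonyl before it is reduced. The hindered hydroxyl may also resist activation while other C–H bonds are oxidised. The choice of bond is intrinsic to the alkoxy radical and is the untested point.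

Fallback: a covalent radical precursor under stannane chain conditions. It removes the oxidant and allows a high, adjustable hydrogen-donor concentration, but it does not change the intrinsic scission preference. It sets out from 19 and comes back at 20. PhSCl/Et3N at −78 °C gives the O-phenylsulfenate F7, and Bu3SnH (0.2 M)/AIBN in benzene at 80 °C releases the same alkoxy radical and reduces the C20 radical, which gives 20.

**Step 19.** Enolisation may be unselective (C12 in place of C14). Intermolecular coupling or α-chlorination by the iron salt may compete with ring closure.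

Fallback: oxidation of isolated neutral enol ethers instead of metal enolates. It sets out from 26 and comes back at 28. LDA (2.2 equiv)/TMSCl gives the bis(trimethylsilyl) enol ether F8, and (NH4)2Ce(NO3)6 with NaHCO3 in MeCN at −20 °C couples the two enol ethers through a radical cation to give 28.

**Step 22.** Hydride may also add to the ring A carbonyl, since both ketones are conjugated and both have a quaternary neighbour. Conjugate reduction at C17 is a further risk.

Fallback: mask the D-ring enone as a saturated ketone. It sets out from 33 and comes back at 34.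
- PhSeSePh/NaBH4 in EtOH, buffered with AcOH, adds selenolate to the unhindered C17 and gives the β-seleno ketone F9. The neopentyl β-carbon of ring A does not accept it.
- NaBH4 in MeOH/CH2Cl2 at −78 °C reduces this saturated ketone in preference to the enone and gives the alcohol F10.
- H2O2/pyridine forms the selenoxide, which eliminates toward C16 and gives 34.

**Step 7.** The alkenyl boronate is flanked by two quaternary carbons, so transmetalation and insertion may be slow and protodeboronation may win.

Fallback: auxiliary-controlled cuprate addition. It sets out from 8 and 3 and comes back at 13.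
- Aldehyde 8 and the (4S)-4-benzyl-3-(diethoxyphosphorylacetyl)oxazolidin-2-one reagent (LiCl, i-Pr2NEt) give the N-enoyl oxazolidinone F11.
- The alkenyllithium from 3 (n-BuLi), turned into its cuprate with CuBr·SMe2, adds anti to the benzyl group of the chelated imide and gives the (3R) adduct F12.
- Lithium allyloxide in allyl alcohol cleaves the auxiliary and gives 13.

**Step 23.** The neopentyl dioxolane may need more acid than the 15-hydroxy-16-ene tolerates, which would isomerise the allylic alcohol to a 16-methyl 15-ketone.

Fallback: remove the dioxolane before the allylic alcohol exists. It sets out from 33 and comes back at 35.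
- More forcing aqueous acid (TsOH·H2O, acetone/H2O, 50 °C) on the bis-enone gives the free aldehyde F13 with a free C13 hydroxyl.
- CeCl3·7H2O/HC(OMe)3 in MeOH masks the aldehyde in the flask as its dimethyl acetal F14.
- NaBH4 at −78 °C reduces C15 to the alcohol F15.
- Brief dilute acid in the work-up cleaves the labile dimethyl acetal and gives 35.

## Further compounds

F1 | step 12 | (3R)-3-(8,8-dimethyl-1,4-dioxaspiro[4.5]dec-6-en-6-yl)-5-(2-methyl-1,3-dioxolan-2-yl)pentan-1-ol | CC1(OCCO1)CC[C@H](CCO)C2=CC(C)(C)CCC23OCCO3
F2 | step 12 | 8,8-dimethyl-6-[(3R)-1-(2-methyl-1,3-dioxolan-2-yl)-5-(prop-2-en-1-yloxy)pentan-3-yl]-1,4-dioxaspiro[4.5]dec-6-ene | CC1(OCCO1)CC[C@H](CCOCC=C)C2=CC(C)(C)CCC23OCCO3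
F3 | step 12 | 4,4-dimethyl-2-[(3R)-1-(2-methyl-1,3-dioxolan-2-yl)-5-(prop-2-en-1-yloxy)pentan-3-yl]cyclohex-2-en-1-one | CC1(OCCO1)CC[C@H](CCOCC=C)C2=CC(C)(C)CCC2=O
F4 | step 12 | {[(3R)-3-(3,3-dimethyl-6-oxocyclohex-1-en-1-yl)-5-(2-methyl-1,3-dioxolan-2-yl)pentyl]oxy}acetaldehyde | CC1(OCCO1)CC[C@H](CCOCC=O)C2=CC(C)(C)CCC2=O
F5 | step 12 | 2-[(3R)-5-{[(Z)-2-[(tert-butyldimethylsilyl)oxy]ethenyl]oxy}-1-(2-methyl-1,3-dioxolan-2-yl)pentan-3-yl]-4,4-dimethylcyclohex-2-en-1-one | CC1(OCCO1)CC[C@H](CCO/C=C\O[Si](C)(C)C(C)(C)C)C2=CC(C)(C)CCC2=O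
F6 | step 12 | 7-deoxo analogue of 18 (tetrahydropyran in place of the δ-lactone, C7 a methylene) | CC1(OCCO1)CC[C@@H]2CCO[C@H]3[C@@H](O[Si](C)(C)C(C)(C)C)[C@@H]4C(C)(C)CCC(=O)[C@]234
F7 | step 14 | O-(phenylsulfanyl) derivative of cyclobutanol 19 (benzenesulfenate ester at O6) | CC1(OCCO1)CC[C@@H]2CC(=O)O[C@H]3[C@@H](OSc5ccccc5)[C@@H]4C(C)(C)CCC(=O)[C@]234
F8 | step 19 | bis(trimethylsilyl) enol ether of 26 (C8=C15 and C13=C14 silyl enol ethers) | C=C(O[Si](C)(C)C)CC[C@@H]1C(=C(C)O[Si](C)(C)C)C(=O)OC[C@]12C(=O)C=CC(C)(C)[C@H]2C3OCCO3
F9 | step 22 | 17-(phenylselanyl)-16,17-dihydro derivative of 33 (C16 epimers) | c1ccccc1[Se]CC2C(=O)[C@]34C[C@@]2(O[Si](C)(C)C)CC[C@H]3[C@]5(COC4=O)C(=O)C=CC(C)(C)[C@H]5C6OCCO6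
F10 | step 22 | (15R)-15-hydroxy-17-(phenylselanyl)-16,17-dihydro derivative of 34 (C16 epimers) | c1ccccc1[Se]CC2[C@@H](O)[C@]34C[C@@]2(O[Si](C)(C)C)CC[C@H]3[C@]5(COC4=O)C(=O)C=CC(C)(C)[C@H]5C6OCCO6
F11 | step 7 | (4S)-4-benzyl-3-[(2E)-5-(2-methyl-1,3-dioxolan-2-yl)pent-2-enoyl]-1,3-oxazolidin-2-one | CC1(OCCO1)CC/C=C/C(=O)N2[C@@H](Cc3ccccc3)COC2=O
F12 | step 7 | (4S)-4-benzyl-3-[(3R)-3-(8,8-dimethyl-1,4-dioxaspiro[4.5]dec-6-en-6-yl)-5-(2-methyl-1,3-dioxolan-2-yl)pentanoyl]-1,3-oxazolidin-2-one | CC1(OCCO1)CC[C@H](CC(=O)N2[C@@H](Cc3ccccc3)COC2=O)C4=CC(C)(C)CCC45OCCO5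
F13 | step 23 | 13-hydroxy-1,6,15-trioxo-6,7-seco-ent-kaura-2,16-dien-7,20-olide (15-ketone of 35) | C=C1C(=O)[C@]23C[C@@]1(O)CC[C@H]2[C@]1(COC3=O)C(=O)C=CC(C)(C)[C@H]1C=O
F14 | step 23 | C6 dimethyl acetal of F13 | C=C1C(=O)[C@]23C[C@@]1(O)CC[C@H]2[C@]1(COC3=O)C(=O)C=CC(C)(C)[C@H]1C(OC)OC
F15 | step 23 | C6 dimethyl acetal of 35 | C=C1[C@@H](O)[C@]23C[C@@]1(O)CC[C@H]2[C@]1(COC3=O)C(=O)C=CC(C)(C)[C@H]1C(OC)OC
A1 | alternative 1 | 15-O-(tert-butyldimethylsilyl) ether of 35 | C=C1[C@@H](O[Si](C)(C)C(C)(C)C)[C@]23C[C@@]1(O)CC[C@H]2[C@]1(COC3=O)C(=O)C=CC(C)(C)[C@H]1C=O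
A2 | alternative 2 | cyclohexene carboxylic acid with quaternary C8 (carboxyl C7 and a 3-(trimethylsilyl)prop-2-ynyl group), C13 dioxolane, C11=C12 alkene, and on C9 the ring A unit carrying the C20 silyl ether and the C6 dimethyl acetal | OC(=O)[C@@]1(CC#C[Si](C)(C)C)CC2(OCCO2)C=C[C@H]1[C@]3(CO[Si](C)(C)C(C)(C)C)C(=O)CCC(C)(C)[C@H]3C(OC)OC
A3 | alternative 3 | lactone-fused cyclohexanone with the ketone at C13, hydrogen on C8, saturated ring A ketone and C6 dimethyl acetal | [C@H]23CC(=O)CC[C@H]2[C@]1(COC3=O)C(=O)CCC(C)(C)[C@H]1C(OC)OC
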